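The flavone is cut at O1–C2. Ring C is closed by an electrophile-induced 6-endo cyclisation of an aryl ynone: an ortho methoxy oxygen becomes O1 and loses its methyl group, while iodine lands on C3 as the handle for the C3 methoxy group. The step exploits the symmetry of ring A: with O1 written as a methoxy group, the ring is symmetric about the C4a–C7 axis (C5 matches C8a, C6 matches C8), so both ortho methoxy groups of the precursor give the same chromone. The precursor is 1-[4-(benzyloxy)-2,3,5,6-tetramethoxyphenyl]-3-(4-methoxyphenyl)prop-2-yn-1-one; its benzyl ether masks the C7 hydroxyl.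

Key step: step 5

Remark: 4-(benzyloxy)-3,5-dimethoxybenzaldehyde (the benzyl ether of syringaldehyde) is taken as a catalogue compound, so the C7 protecting group is in place from the start.

Step 1
Reactants: 1 4-(benzyloxy)-3,5-dimethoxybenzaldehyde
Product: 3 4-(benzyloxy)-2,6-dibromo-3,5-dimethoxybenzaldehyde, via monobromo aldehyde 2 (not isolated)
Conditions: Br2 (2.5 equiv), NaOAc, AcOH, rt → 45 °C
Reagents that add atoms: bromine, BrBr
Why: Electrophilic aromatic bromination should take place at C2 and C6, the only free positions of the alkoxy-substituted ring and each ortho to one methoxy group and para to the other, while the acetate buffer traps HBr so that the benzyl ether survives and the unactivated benzyl ring does not compete.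

Step 2
Reactants: 3 4-(benzyloxy)-2,6-dibromo-3,5-dimethoxybenzaldehyde
Product: 5 4-(benzyloxy)-2,3,5,6-tetramethoxybenzaldehyde, via bromo trimethoxy aldehyde 4 (not isolated)
Conditions: NaOMe (6 equiv), CuBr (30 mol %), MeOH–DMF, 100 °C
Reagents that add atoms: sodium methoxide, C[O-].[Na+]
Why: Ullmann-type copper-catalysed methoxylation of aryl bromides should replace both C–Br bonds, since each lies ortho to the aldehyde, which accelerates the copper-mediated substitution, and the non-enolisable aldehyde and the benzyl ether tolerate methoxide.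

Step 3
Reactants: 5 4-(benzyloxy)-2,3,5,6-tetramethoxybenzaldehyde; 6 4-ethynylanisole
Product: 8 rac-1-[4-(benzyloxy)-2,3,5,6-tetramethoxyphenyl]-3-(4-methoxyphenyl)prop-2-yn-1-ol, via lithium 4-methoxyphenylacetylide 7 (not isolated)
Conditions: 6, n-BuLi, THF, −78 °C; then 5, −78 → 0 °C; aq NH4Cl
Reagents that add atoms: none
Why: 1,2-Addition of a lithium acetylide to a non-enolisable aldehyde should give the propargylic alcohol as a racemate, which is acceptable because the carbinol carbon becomes the ketone in the next step.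

Step 4
Reactants: 8 rac-1-[4-(benzyloxy)-2,3,5,6-tetramethoxyphenyl]-3-(4-methoxyphenyl)prop-2-yn-1-ol
Product: 9 1-[4-(benzyloxy)-2,3,5,6-tetramethoxyphenyl]-3-(4-methoxyphenyl)prop-2-yn-1-one
Conditions: MnO2 (activated, excess), CH2Cl2, rt
Reagents that add atoms: none
Why: MnO2 oxidation of a benzylic and propargylic secondary alcohol proceeds under neutral conditions, which avoids ionisation of the electron-rich carbinol and removes the only stereocentre of the route.

Step 5
Reactants: 9 1-[4-(benzyloxy)-2,3,5,6-tetramethoxyphenyl]-3-(4-methoxyphenyl)prop-2-yn-1-one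
Product: 11 7-(benzyloxy)-3-iodo-5,6,8-trimethoxy-2-(4-methoxyphenyl)-4H-chromen-4-one, via O-methyl oxonium chloride 10 (not isolated)
Conditions: ICl (1.5 equiv), CH2Cl2, −78 °C → rt; aq Na2S2O3
Reagents that add atoms: iodine monochloride, ClI
Why: ICl delivers an iodine cation to the alkyne of 9 and an ortho methoxy oxygen attacks the activated triple bond anti to iodine at the carbon that carries the anisyl group, which forms O1–C2 and C3–I and gives the O-methyl oxonium salt 10; chloride then removes the methyl group by SN2 and releases chloromethane. The closest known reaction type is the ICl-induced electrophilic cyclisation of 2-methoxyaryl alkynones to 3-iodochromones. Ring C is closed in the 6-endo-dig mode and no stereocentre is created. The step needs 6-endo rather than 5-exo closure, and this is secured by the 4-methoxyphenyl group, which stabilises positive charge at the future C2, and by the carbonyl group, which disfavours cationic character at the alpha carbon. A choice between the two ortho methoxy groups does not arise, because the aryl ring of 9 is symmetric about its C1–C4 axis (the C4a–C7 axis of the chromone), so both closures give 11. Ring A carries no hydrogen and the reaction is run cold with a small excess of ICl, so aromatic iodination is limited to a possible minor reaction on ring B, and the benzyl ether in the para position cannot take part in ring closure.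

Step 6
Reactants: 11 7-(benzyloxy)-3-iodo-5,6,8-trimethoxy-2-(4-methoxyphenyl)-4H-chromen-4-one
Product: 12 7-(benzyloxy)-3,5,6,8-tetramethoxy-2-(4-methoxyphenyl)-4H-chromen-4-one
Conditions: NaOMe (3 equiv), CuBr (20 mol %), 1,10-phenanthroline (40 mol %), MeOH–toluene, 80 °C
Reagents that add atoms: sodium methoxide, C[O-].[Na+]
Why: Ullmann-type copper-catalysed C–O coupling of an sp2 iodide with methoxide should replace the C3 iodide, since the C3–I bond of the vinylogous ester is activated toward copper insertion, the phenanthroline ligand allows a moderate temperature, and the C2 aryl group hinders conjugate addition.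

Step 7
Reactants: 12 7-(benzyloxy)-3,5,6,8-tetramethoxy-2-(4-methoxyphenyl)-4H-chromen-4-one
Product: 13 7-hydroxy-3,5,6,8-tetramethoxy-2-(4-methoxyphenyl)-4H-chromen-4-one
Conditions: H2 (1 atm), 10% Pd/C, EtOAc–MeOH, rt
Reagents that add atoms: none
Why: Catalytic hydrogenolysis of a benzyl aryl ether over zerovalent palladium on carbon at ambient pressure should free the C7 hydroxyl while the tetrasubstituted C2=C3 bond, the ketone and the methyl ethers stay intact; the product is achiral.

Compound list
1 | 4-(benzyloxy)-3,5-dimethoxybenzaldehyde | COc1cc(C=O)cc(OC)c1OCc1ccccc1 | starting material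
2 | 4-(benzyloxy)-2-bromo-3,5-dimethoxybenzaldehyde (formed in the flask) | COc1cc(C=O)c(Br)c(OC)c1OCc1ccccc1 | intermediate
3 | 4-(benzyloxy)-2,6-dibromo-3,5-dimethoxybenzaldehyde | COc1c(Br)c(C=O)c(Br)c(OC)c1OCc1ccccc1 | intermediate
4 | 4-(benzyloxy)-2-bromo-3,5,6-trimethoxybenzaldehyde (formed in the flask) | COc1c(OC)c(C=O)c(Br)c(OC)c1OCc1ccccc1 | intermediate
5 | 4-(benzyloxy)-2,3,5,6-tetramethoxybenzaldehyde | COc1c(OC)c(C=O)c(OC)c(OC)c1OCc1ccccc1 | intermediate
6 | 4-ethynylanisole (1-ethynyl-4-methoxybenzene) | C#Cc1ccc(OC)cc1 | starting material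
7 | lithium (4-methoxyphenyl)acetylide (formed in the flask) | [Li]C#Cc1ccc(OC)cc1 | intermediate
8 | rac-1-[4-(benzyloxy)-2,3,5,6-tetramethoxyphenyl]-3-(4-methoxyphenyl)prop-2-yn-1-ol (racemate, one stereocentre, not defined) | COc1ccc(C#CC(O)c2c(OC)c(OC)c(OCc3ccccc3)c(OC)c2OC)cc1 | intermediate
9 | 1-[4-(benzyloxy)-2,3,5,6-tetramethoxyphenyl]-3-(4-methoxyphenyl)prop-2-yn-1-one | COc1ccc(C#CC(=O)c2c(OC)c(OC)c(OCc3ccccc3)c(OC)c2OC)cc1 | intermediate
10 | 7-(benzyloxy)-3-iodo-5,6,8-trimethoxy-2-(4-methoxyphenyl)-1-methyl-4-oxo-4H-chromen-1-ium chloride (formed in the flask) | COc1ccc(C2=C(I)C(=O)c3c(OC)c(OC)c(OCc4ccccc4)c(OC)c3[O+]2C)cc1.[Cl-] | intermediate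
11 | 7-(benzyloxy)-3-iodo-5,6,8-trimethoxy-2-(4-methoxyphenyl)-4H-chromen-4-one | COc1ccc(-c2oc3c(OC)c(OCc4ccccc4)c(OC)c(OC)c3c(=O)c2I)cc1 | intermediate
12 | 7-(benzyloxy)-3,5,6,8-tetramethoxy-2-(4-methoxyphenyl)-4H-chromen-4-one | COc1ccc(-c2oc3c(OC)c(OCc4ccccc4)c(OC)c(OC)c3c(=O)c2OC)cc1 | intermediate
13 | 7-hydroxy-3,5,6,8-tetramethoxy-2-(4-methoxyphenyl)-4H-chromen-4-one | COc1ccc(-c2oc3c(OC)c(O)c(OC)c(OC)c3c(=O)c2OC)cc1 | target

Total step count: 7. Longest linear sequence: 7 steps (1 → 3 → 5 → 8 → 9 → 11 → 12 → 13); alkyne 6 enters in step 3.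

Steps most likely to fail

1. Step 6 (methoxylation at C3). What may go wrong: methoxide adds to C2 of the iodochromone and opens or contracts the pyranone ring, or the iodide is lost reductively before the C–O bond forms. The fallback sets out from 11 and returns at 12. Iodine–magnesium exchange with iPrMgCl·LiCl (THF, −78 °C) and trapping of the C3-magnesiated flavone with B(OMe)3 should give dimethyl [7-(benzyloxy)-5,6,8-trimethoxy-2-(4-methoxyphenyl)-4-oxo-4H-chromen-3-yl]boronate F1. This is oxidised in the same flask (H2O2, AcOH) to the flavonol 7-(benzyloxy)-3-hydroxy-5,6,8-trimethoxy-2-(4-methoxyphenyl)-4H-chromen-4-one F2. O-Methylation of F2 (MeI, K2CO3, acetone) then gives 12. Borylation and oxidation of C3-metalated flavones to flavonols is established chemistry, and no free alkoxide is present at elevated temperature.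

2. Step 5 (key step). What may go wrong: iodination of ring B or attack on the benzyl ether by excess ICl, or incomplete dealkylation of the oxonium intermediate. The fallback sets out from 5 and returns at 11; it generates the phenol first and closes ring C by conjugate addition.
- Chelation-controlled cleavage of one of the two equivalent ortho methyl ethers with MgI2·OEt2 (Et2O–toluene) should give 4-(benzyloxy)-2-hydroxy-3,5,6-trimethoxybenzaldehyde F3.
- Addition of 7 (2.2 equiv, THF) gives the diol rac-1-[4-(benzyloxy)-2-hydroxy-3,5,6-trimethoxyphenyl]-3-(4-methoxyphenyl)prop-2-yn-1-ol F4.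
- MnO2 oxidation gives the hydroxyaryl ynone 1-[4-(benzyloxy)-2-hydroxy-3,5,6-trimethoxyphenyl]-3-(4-methoxyphenyl)prop-2-yn-1-one F5.
- Et2NH in EtOH closes ring C through the enaminone to the flavone 7-(benzyloxy)-5,6,8-trimethoxy-2-(4-methoxyphenyl)-4H-chromen-4-one F6.
- C3 lithiation (LDA, THF, −78 °C) and quenching with I2 gives 11.

3. Step 2 (double methoxylation). What may go wrong: reductive debromination or stalling after the first substitution, together with slow loss of the aldehyde during long heating in methoxide. The fallback sets out from 1 and returns at 5, and installs the two oxygens one at a time. Monobromination of 1 (NBS, 1.05 equiv, MeCN) with isolation of 2 is followed by a single Ullmann methoxylation (NaOMe, CuBr, MeOH–DMF) to 4-(benzyloxy)-2,3,5-trimethoxybenzaldehyde F7. Bromination of its one free ring position (NBS, MeCN) gives 4, isolated this time, and a second single methoxylation gives 5. Material that loses bromine in the one-pot version is F7 itself and can be fed into this sequence.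

Further compounds
F1 | step 6 | dimethyl [7-(benzyloxy)-5,6,8-trimethoxy-2-(4-methoxyphenyl)-4-oxo-4H-chromen-3-yl]boronate | COB(OC)c1c(-c2ccc(OC)cc2)oc2c(OC)c(OCc3ccccc3)c(OC)c(OC)c2c1=O
F2 | step 6 | 7-(benzyloxy)-3-hydroxy-5,6,8-trimethoxy-2-(4-methoxyphenyl)-4H-chromen-4-one | COc1ccc(-c2oc3c(OC)c(OCc4ccccc4)c(OC)c(OC)c3c(=O)c2O)cc1
F3 | step 5 | 4-(benzyloxy)-2-hydroxy-3,5,6-trimethoxybenzaldehyde | COc1c(OC)c(C=O)c(O)c(OC)c1OCc1ccccc1
F4 | step 5 | rac-1-[4-(benzyloxy)-2-hydroxy-3,5,6-trimethoxyphenyl]-3-(4-methoxyphenyl)prop-2-yn-1-ol | COc1ccc(C#CC(O)c2c(O)c(OC)c(OCc3ccccc3)c(OC)c2OC)cc1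
F5 | step 5 | 1-[4-(benzyloxy)-2-hydroxy-3,5,6-trimethoxyphenyl]-3-(4-methoxyphenyl)prop-2-yn-1-one | COc1ccc(C#CC(=O)c2c(O)c(OC)c(OCc3ccccc3)c(OC)c2OC)cc1
F6 | step 5 | 7-(benzyloxy)-5,6,8-trimethoxy-2-(4-methoxyphenyl)-4H-chromen-4-one | COc1ccc(-c2cc(=O)c3c(OC)c(OC)c(OCc4ccccc4)c(OC)c3o2)cc1
F7 | step 2 | 4-(benzyloxy)-2,3,5-trimethoxybenzaldehyde | COc1cc(C=O)c(OC)c(OC)c1OCc1ccccc1
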